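One equivalent of X per Z charged was the unit the meeting chose, which puts the summer run at 1.20, the midnight run at 1.90 and eta at 1.50.

| flask | Z | X | remark | time |
|---|---|---|---|---|
| summer | 0.010 M | 12 mM | run made earlier |  |
| midnight | 0.010 M | 19 mM | run made earlier |  |
| eta | 0.010 M | 15.0 mM |  | 25 min |
| gamma | 0.010 M | 25.0 mM |  | 25 min |

| run | time / min | J / % | Q / % | Z / % |
|---|---|---|---|---|
| summer | 1.33 | 1.5 | 15.6 | 82.4 |
| summer | 3.00 | 2.3 | 26.7 | 68.7 |
| summer | 6.00 | 1.2 | 35.0 | 50.8 |
| summer | 10.0 | 2.8 | 35.1 | 36.7 |
| summer | 12.0 | 2.2 | 34.3 | 32.4 |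
| summer | 20.0 | 4.1 | 23.9 | 20.5 |
| midnight | 1.33 | 1.6 | 23.5 | 74.8 |
| midnight | 3.00 | 1.6 | 37.4 | 54.6 |
| midnight | 6.00 | 2.9 | 45.8 | 33.7 |
| midnight | 10.0 | 4.1 | 43.4 | 19.3 |
| midnight | 12.0 | 4.7 | 39.7 | 14.7 |
| midnight | 20.0 | 7.2 | 20.8 | 6.1 |

(scatter of a reading: 0.5 percentage points)

- which of these holds the largest part of the Z at the end of eta (Z / Q / J)
- which of these holds the largest part of the Z at the end of gamma (Z / Q / J)
- final J in eta, as a percentage of the Z charged

- a reading or a percentage of Q counts all its forms, free or not

The analyst took the last readings, at 20.0 min, and divided J by the fraction of Z lost and by the equivalents. She reported 0.0430 for the summer run and 0.0404 for the midnight run, and said that a scatter of 0.5 percentage points on a J of 4.1 % covers that gap. She therefore proposed their mean, 0.0417, as the J share, the J made per Z lost per equivalent of X charged.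

The kineticist objected that eta still needed its loss of Z. She proposed a first round in which all Z in eta is taken as lost, which gives 6.25 % of J. For the second round she assumed one X used per Z and fitted the second-order law to the same readings, in fractions of the charge, which gave 0.121 min⁻¹. That law leaves 8.60 % of Z in eta at 25 min. Put back into the share, this gives 5.71 % of J, and the meeting adopted that figure.

The forecast named Q for eta and J for gamma, with 6 % of J in eta, above this reckoning, and wrote of gamma: “J narrowly leads, though this is a close call”.

The flasks give Q in eta and J in gamma, with 5.85 % of J in eta.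

    Z → L (k = 4.20 × 10⁻⁶ s⁻¹)
    G ⇌ Q, rate k2*(cs2 - [Q]) while solid is left; crystals form when [Q] > cs2 (solubility = 0.600 mM, k = 0.140 s⁻¹)
    Q + X → D + J (k = 0.0830 M⁻¹ s⁻¹)
    D + Q → E (k = 2.10 M⁻¹ s⁻¹)
    Z + X → D + Q (k = 0.210 M⁻¹ s⁻¹)

Eta holds 8.71 % of Z against the 8.60 % reckoned, so its own J share is 0.0428. The neighbour flask is eta with 0.0060 M of X, which is 0.600 equivalent, so X is the limiting reagent there and 12.6 % of its charge remains at the end. Round one gives 2.50 % of J in the neighbour flask. The law then leaves 48.7 % of Z, and round two gives 1.28 % of J. The neighbour flask ends with 48.8 % of Z and 1.65 % of J, a J share of 0.0536.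

(The data were computed with made-up constants; the scatter is artificial.)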